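All runs were generated by integration from invented constants; the scatter is artificial.

Before the flask is left stirring for 15 h on less reagent than substrate, settle what it will hold.

| setting | south-west | south | flask |
|---|---|---|---|
| substrate | 0.014 M (fed, over 4.0 h) | 0.014 M (fed, over 4.0 h) | 0.014 M (fed, over 4.0 h) |
| reagent in the second phase | 1.3 equiv | 2.1 equiv | 0.950 equiv |
| remark | run made earlier | run made earlier |  |
| time |  |  | 15 h |
| volume of the second phase over the first |  |  | 0.25 |

- south-west (time / h: target / %): 0.833: 0.4; 2.50: 0; 4.00: 2.1; 6.00: 4.7; 10.0: 5.3
- south (time / h: target / %): 0.667: 0; 1.33: 0.5; 2.50: 0.5; 5.00: 3.0; 10.0: 8.5

(each reading ± 0.5 percentage points)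

- in the second phase: reagent in the second phase; everything else is in the first
- charges count per volume of the first phase; a concentration in a rate is the amount of a species over the volume of its own phase; every rate counts per litre of the first phase
- the earlier runs hold the two phases in the same ratio of volumes as the flask asked about
- percentages count the whole charge, also what has not yet gone in

1. amount of target in percent of the substrate charged, at 50 min, 4.0 h and 15 h

**What do you read from the runs?** Target lags while substrate goes in. I try a rate of target proportional to c(substrate) times the equivalents of reagent, with substrate taken as barely consumed: an apparent pseudo-first-order law.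

**Which clock does that law run on?** Exposure, the hours the whole charge would need to stand to match what the fed substrate has seen. It is t·t/(2·tf) during the feed and t − tf/2 afterwards, so 8.00 h at 10.0 h.

**And the constant?** The yield constant is the fraction of the charge turned into target per equivalent and per hour of exposure 0.00506 h⁻¹, read from the south run. The south-west run gives 0.00510 h⁻¹, the same within the scatter.

**Where is it weak?** At 6.00 h the south-west run reads 4.7%, while the constant gives 2.63% and the scatter is 0.5 percentage points. That reading yields 0.00904 h⁻¹, higher than the south run's, so in the south-west run the constant may sink with time.

**Your numbers?** Mine are 0.0417%, 0.961% and 6.25%.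

**And the forecast?** It gives 0.05%, 1.1% and 5.5%. Its last figure stands below mine, and of that figure it says: “I shade the last down for possible plateauing”.

The flask gives 0.0213%, 1.35% and 5.51%, so the forecast is right within the tolerance, under this scheme:

    reagent in the reaction phase ⇌ reagent in the second phase, rate k1*([reagent in the reaction phase] - [reagent in the second phase]/K1) per volume of the first phase (partition coefficient = 38.0, kL = 0.00136 min⁻¹)
    substrate + reagent in the reaction phase → target (k = 0.678 M⁻¹ min⁻¹)
    reagent in the reaction phase + target → over-reacted product (k = 1.26 M⁻¹ min⁻¹)
    substrate + target → side product (k = 0.0714 M⁻¹ min⁻¹)

At 15.0 h the flask holds 4.83% side product, each one counted as two, beside its target. Its own yield constant at that time is 0.00446 h⁻¹, lower than the one read from the south run. A forecast from that constant would be wrong at more time: the same flask at twice the time holds 7.31% where the constant from the south run gives 13.5%, a yield constant of 0.00275 h⁻¹.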